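**Strategy.** The pyran and the oxepine are disconnected together at O1–C2 and Ca–C6′ (ring B), which leads back to an open-chain α-aryl γ,δ-epoxy aldehyde. Two features are used: O1–C2 (quaternary) next to C3–O is what anti opening of a trisubstituted epoxide leaves behind, and Ca, bonded to O1, Cb and ring B, is an oxocarbenium carbon caught by an arene. In one operation the aldehyde oxygen opens the nerol-derived epoxide at its tertiary carbon (pyran, C2 by inversion) and ring B closes the oxepine on the resulting cation. The precursor, aldehyde 13, carries ring A with its prenyl group, the silylated ring B aryl ether and the Sharpless epoxide. Dehydrogenation and desilylation follow.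

Key step: step 9

**Labels.** Pyran: O1, C2 (quaternary), C3 (carbinol), C4 (CH2), Cb (bonded to ring A), Ca (bonded to O1 and ring B). Ring A is the prenylated ring. Ring B: C1′ (ether oxygen), C3′ (oxygen), C6′ (bonded to Ca, para to C3′–O), C2′ (between the two oxygens).

**Assumption.** Methyl 2,4-dihydroxyphenylacetate 1, boronic acid 4 and stannane 6 are taken as commercial (1 is otherwise one Fischer esterification from the acid).

**Remark on the chemistry.** The target is (2S,3S) in the pyran numbering; with inversion at C2 and retention at C3 this requires (2S,3R)-2,3-epoxynerol, i.e. the L-(+)-tartrate series. Ring B has two carbons ortho to its ether oxygen that can reach Ca (C2′ and C6′); the route relies on the unhindered C6′.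

**Route**

Step 1
Reactants: 1 methyl 2-(2,4-dihydroxyphenyl)acetate
Product: 2 methyl 2-[2-hydroxy-4-(triisopropylsilyloxy)phenyl]acetate
Conditions: TIPSCl (1.05 equiv), imidazole, CH2Cl2, 0 °C
Reagents that add atoms: triisopropylsilyl chloride, CC(C)[Si](Cl)(C(C)C)C(C)C
Why: Sterically controlled phenol silylation; the bulky chlorosilane should take the open 4-hydroxyl in preference to the 2-hydroxyl, which is flanked by the acetate arm and hydrogen-bonded to its carbonyl.

Step 2
Reactants: 2 methyl 2-[2-hydroxy-4-(triisopropylsilyloxy)phenyl]acetate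
Product: 3 methyl 2-[2-hydroxy-5-iodo-4-(triisopropylsilyloxy)phenyl]acetate
Conditions: NIS (1.05 equiv), MeCN, 0 °C → rt
Reagents that add atoms: N-iodosuccinimide, O=C1CCC(=O)N1I
Why: Electrophilic aromatic iodination; the free 2-hydroxyl directs para to ring position 5 (also ortho to the silyloxy group), while position 3 is wedged between the hydroxyl and the TIPS ether.

Step 3
Reactants: 3 methyl 2-[2-hydroxy-5-iodo-4-(triisopropylsilyloxy)phenyl]acetate; 4 [3-(tert-butyldimethylsilyloxy)phenyl]boronic acid
Product: 5 methyl 2-[2-[3-(tert-butyldimethylsilyloxy)phenoxy]-5-iodo-4-(triisopropylsilyloxy)phenyl]acetate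
Conditions: Cu(OAc)2 (1.5 equiv), pyridine, 4 Å MS, CH2Cl2, dry air, rt
Reagents that add atoms: none
Why: Chan–Lam copper(II)-mediated O-arylation of the phenol by the arylboronic acid at room temperature, mild enough for both aryl silyl ethers, the methyl ester and the aryl iodide.

Step 4
Reactants: 5 methyl 2-[2-[3-(tert-butyldimethylsilyloxy)phenoxy]-5-iodo-4-(triisopropylsilyloxy)phenyl]acetate; 6 tributyl(3-methylbut-2-en-1-yl)stannane
Product: 7 methyl 2-[2-[3-(tert-butyldimethylsilyloxy)phenoxy]-5-(3-methylbut-2-en-1-yl)-4-(triisopropylsilyloxy)phenyl]acetate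
Conditions: Pd(PPh3)4 (5 mol%), DMF, 80 °C
Reagents that add atoms: none
Why: Stille cross-coupling; oxidative addition into the aryl iodide, prenyl transfer from tin and reductive elimination at the unsubstituted allyl terminus should give the linear prenyl arene under neutral, fluoride-free conditions.

Step 5
Reactants: 8 nerol, (2Z)-3,7-dimethylocta-2,6-dien-1-ol
Product: 9 [(2S,3R)-3-methyl-3-(4-methylpent-3-en-1-yl)oxiran-2-yl]methanol, (2S,3R)-2,3-epoxynerol
Conditions: Ti(OiPr)4 (10 mol%), L-(+)-DET (12 mol%), TBHP, 4 Å MS, CH2Cl2, −20 °C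
Reagents that add atoms: tert-butyl hydroperoxide, CC(C)(C)OO
Why: Katsuki–Sharpless asymmetric epoxidation; the titanium tartrate binds the allylic alcohol, so only the 2,3-alkene reacts, and L-(+)-tartrate sets both epoxide stereocentres as (2S,3R) on the Z-alcohol.

Step 6
Reactants: 9 (2S,3R)-2,3-epoxynerol
Product: 10 (2R,3R)-2-(bromomethyl)-3-methyl-3-(4-methylpent-3-en-1-yl)oxirane (same spatial arrangement as 9; only the descriptor at C2 changes)
Conditions: PPh3, CBr4, NaHCO3 (solid), CH2Cl2, 0 °C
Reagents that add atoms: carbon tetrabromide, BrC(Br)(Br)Br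
Why: Appel bromination of the primary alcohol under neutral conditions (bromide displaces the alkoxyphosphonium group at CH2), leaving the epoxide and its two stereocentres untouched.

Step 7
Reactants: 7 methyl 2-[2-[3-(tert-butyldimethylsilyloxy)phenoxy]-5-(3-methylbut-2-en-1-yl)-4-(triisopropylsilyloxy)phenyl]acetate; 10 (2R,3R)-2-(bromomethyl)-3-methyl-3-(4-methylpent-3-en-1-yl)oxirane
Product: 12 methyl 2-aryl-3-[(2S,3R)-3-methyl-3-(4-methylpent-3-en-1-yl)oxiran-2-yl]propanoate (aryl as in 7; both epimers at the propanoate C2), via lithium ester enolate 11 (not isolated)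
Conditions: LiHMDS, THF, −78 °C; then 10, DMPU, −78 → 0 °C
Reagents that add atoms: none
Why: Ester enolate alkylation (SN2) at the primary oxiranylmethyl bromide, whose trisubstituted epoxide is too hindered to be opened by the enolate; the new α-stereocentre is uncontrolled and need not be controlled because it becomes sp2 in step 10.

Step 8
Reactants: 12 methyl 2-aryl-3-[(2S,3R)-3-methyl-3-(4-methylpent-3-en-1-yl)oxiran-2-yl]propanoate
Product: 13 2-aryl-3-[(2S,3R)-3-methyl-3-(4-methylpent-3-en-1-yl)oxiran-2-yl]propanal (aryl = 2-[3-(tert-butyldimethylsilyloxy)phenoxy]-5-prenyl-4-(triisopropylsilyloxy)phenyl; both α-epimers)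
Conditions: DIBAL-H (1.1 equiv), CH2Cl2, −78 °C; MeOH, then aq. Rochelle salt
Reagents that add atoms: none
Why: DIBAL-H partial reduction of the methyl ester through an aluminium hemiacetal that is stable at −78 °C and releases the aldehyde on work-up; the hindered epoxide and the silyl ethers should be inert at this temperature.

Step 9
Reactants: 13 2-aryl-3-[(2S,3R)-3-methyl-3-(4-methylpent-3-en-1-yl)oxiran-2-yl]propanal
Product: 15 C3-triethylsilyl ether of the 10,11-dihydro pyrano-dibenzoxepine (2S,3S; Ca/Cb epimers; TIPS ether and prenyl on ring A; TBS ether on ring B), via pyranyl oxocarbenium triflate 14 (not isolated)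
Conditions: TESOTf (1.2 equiv), 2,6-di-tert-butyl-4-methylpyridine (1.5 equiv), CH2Cl2, −78 → −40 °C
Reagents that add atoms: triethylsilyl trifluoromethanesulfonate, CC[Si](CC)(CC)OS(=O)(=O)C(F)(F)F
Why: Proposed new method: TESOTf silylates the epoxide oxygen, the free aldehyde oxygen attacks the tertiary epoxide carbon from the rear to give pyranyl oxocarbenium ion 14, ring B adds to Ca through C6′ and the hindered pyridine removes the arenium proton. The closest known reactions are Lewis-acid epoxide openings by a neighbouring carbonyl oxygen (carbonate- or ketone-terminated epoxide cascades, acetonide formation from epoxides and acetone) and oxa-Pictet–Spengler or C-aryl glycoside type arylations of cyclic oxocarbenium ions. The pyran closes by 6-endo opening of the epoxide (against 5-exo at the secondary carbon), the oxepine by a seven-membered intramolecular Friedel–Crafts alkylation. C2 is set by stereospecific inversion at the tertiary epoxide carbon and C3 keeps the configuration of the Z-epoxide from step 5, whereas the Ca and Cb epimers converge in step 10. The step needs tertiary over secondary opening, secured by a weak carbonyl nucleophile meeting an epoxide whose positive charge sits on the methyl-bearing carbon, and arylation at C6′ over C2′ (wedged between two oxygens) and over Prins capture by the homoprenyl alkene, which would need that chain axial while the diaryl ether already holds ring B above Ca. Silyl transfer to the epoxide oxygen is deliberate: a free C3 alkoxide could close onto Ca to a bicyclic acetal, through which the two opening modes would merge and erode the C2/C3 configuration, and the TES ether is needed again in step 10.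

Step 10
Reactants: 15 C3-triethylsilyl ether of the 10,11-dihydro pyrano-dibenzoxepine
Product: 16 tris-silylated pyrano-dibenzo[b,f]oxepine (Ca=Cb enol ether; 2S,3S; C3–OTES, ring A OTIPS, ring B OTBS)
Conditions: DDQ (1.1 equiv), 2,6-dichloropyridine, 4 Å MS, ClCH2CH2Cl, 0 °C → rt
Reagents that add atoms: none
Why: DDQ dehydrogenation; hydride abstraction from Ca–H (a benzylic ether C–H para to the ring B silyloxy group) gives an aryl-stabilised oxocarbenium ion and loss of the benzylic Cb proton gives the conjugated enol ether, while the C3 silyl ether keeps that oxygen from adding to the cation and the TIPS group shields the prenyl methylene.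

Step 11
Reactants: 16 tris-silylated pyrano-dibenzo[b,f]oxepine
Product: 17 CNP0185870.1, (2S,3S)-pyrano-dibenzo[b,f]oxepine triol
Conditions: TBAF (3.5 equiv), AcOH (3.5 equiv), THF, 0 °C → rt
Reagents that add atoms: none
Why: Fluoride-driven cleavage of the three silyl ethers (Si–F bond formation), buffered with acetic acid so that the phenoxides, the enol ether and the o-prenylphenol see neither strong base nor acid; no stereocentre is touched.

**Compound list**

1 | methyl 2-(2,4-dihydroxyphenyl)acetate | COC(=O)Cc1ccc(O)cc1O | starting material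
2 | methyl 2-[2-hydroxy-4-(triisopropylsilyloxy)phenyl]acetate | COC(=O)Cc1ccc(O[Si](C(C)C)(C(C)C)C(C)C)cc1O | intermediate
3 | methyl 2-[2-hydroxy-5-iodo-4-(triisopropylsilyloxy)phenyl]acetate | COC(=O)Cc1cc(I)c(O[Si](C(C)C)(C(C)C)C(C)C)cc1O | intermediate
4 | [3-(tert-butyldimethylsilyloxy)phenyl]boronic acid | CC(C)(C)[Si](C)(C)Oc1cccc(B(O)O)c1 | starting material
5 | methyl 2-[2-[3-(tert-butyldimethylsilyloxy)phenoxy]-5-iodo-4-(triisopropylsilyloxy)phenyl]acetate | COC(=O)Cc1cc(I)c(O[Si](C(C)C)(C(C)C)C(C)C)cc1Oc1cccc(O[Si](C)(C)C(C)(C)C)c1 | intermediate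
6 | tributyl(3-methylbut-2-en-1-yl)stannane | CCCC[Sn](CCCC)(CCCC)CC=C(C)C | starting material
7 | methyl 2-[2-[3-(tert-butyldimethylsilyloxy)phenoxy]-5-(3-methylbut-2-en-1-yl)-4-(triisopropylsilyloxy)phenyl]acetate | COC(=O)Cc1cc(CC=C(C)C)c(O[Si](C(C)C)(C(C)C)C(C)C)cc1Oc1cccc(O[Si](C)(C)C(C)(C)C)c1 | intermediate
8 | nerol, (2Z)-3,7-dimethylocta-2,6-dien-1-ol | CC(C)=CCC/C(C)=C\CO | starting material
9 | [(2S,3R)-3-methyl-3-(4-methylpent-3-en-1-yl)oxiran-2-yl]methanol | CC(C)=CCC[C@@]1(C)O[C@H]1CO | intermediate
10 | (2R,3R)-2-(bromomethyl)-3-methyl-3-(4-methylpent-3-en-1-yl)oxirane | CC(C)=CCC[C@@]1(C)O[C@H]1CBr | intermediate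
11 | lithium enolate of ester 7 | [Li+].COC([O-])=Cc1cc(CC=C(C)C)c(O[Si](C(C)C)(C(C)C)C(C)C)cc1Oc1cccc(O[Si](C)(C)C(C)(C)C)c1 | intermediate (not isolated)
12 | methyl 2-aryl-3-[(2S,3R)-3-methyl-3-(4-methylpent-3-en-1-yl)oxiran-2-yl]propanoate, both α-epimers | CC(C)=CCC[C@@]1(C)O[C@H]1CC(C(=O)OC)c1cc(CC=C(C)C)c(O[Si](C(C)C)(C(C)C)C(C)C)cc1Oc1cccc(O[Si](C)(C)C(C)(C)C)c1 | intermediate
13 | 2-aryl-3-[(2S,3R)-3-methyl-3-(4-methylpent-3-en-1-yl)oxiran-2-yl]propanal, both α-epimers (key-step precursor) | CC(C)=CCC[C@@]1(C)O[C@H]1CC(C=O)c1cc(CC=C(C)C)c(O[Si](C(C)C)(C(C)C)C(C)C)cc1Oc1cccc(O[Si](C)(C)C(C)(C)C)c1 | intermediate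
14 | pyranyl oxocarbenium triflate (O1=CaH cation; C2 S, C3 S with OTES; Cb bears ring A) | CC(C)=CCC[C@]1(C)[O+]=CC(C[C@@H]1O[Si](CC)(CC)CC)c1cc(CC=C(C)C)c(O[Si](C(C)C)(C(C)C)C(C)C)cc1Oc1cccc(O[Si](C)(C)C(C)(C)C)c1.[O-]S(=O)(=O)C(F)(F)F | intermediate (not isolated)
15 | C3-triethylsilyl ether of the 10,11-dihydro pyrano-dibenzoxepine (2S,3S; Ca/Cb epimers; key-step product) | CC(C)=CCC[C@]1(C)OC2C(C[C@@H]1O[Si](CC)(CC)CC)c1cc(CC=C(C)C)c(O[Si](C(C)C)(C(C)C)C(C)C)cc1Oc1cc(O[Si](C)(C)C(C)(C)C)ccc12 | intermediate
16 | tris-silylated pyrano-dibenzo[b,f]oxepine (2S,3S) | CC(C)=CCC[C@]1(C)OC2=C(C[C@@H]1O[Si](CC)(CC)CC)c1cc(CC=C(C)C)c(O[Si](C(C)C)(C(C)C)C(C)C)cc1Oc1cc(O[Si](C)(C)C(C)(C)C)ccc12 | intermediate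
17 | CNP0185870.1: C2 (S) with methyl and 4-methylpent-3-enyl, C3 (S) hydroxyl, prenyl and hydroxyl on ring A, hydroxyl on ring B | CC(C)=CCC[C@]1(C)OC2=C(C[C@@H]1O)c1cc(CC=C(C)C)c(O)cc1Oc1cc(O)ccc12 | target

**Count.** Total steps: 11. Longest linear sequence: 9 (steps 1–4 and 7–11).

**Steps most likely to fail**

1. Step 9 (proposed new method). What may go wrong:
   - opening of the epoxide at the secondary carbon or through a free tertiary cation, with loss of regio- and stereocontrol;
   - capture of the cation by the homoprenyl alkene instead of ring B;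
   - 1,2-hydride shift of the activated epoxide (Meinwald rearrangement).

   Fallback, known chemistry, from 12 to 15: the two bond formations are separated. BF3·OEt2 (CH2Cl2, −78 °C, aqueous work-up) lets the ester carbonyl open the epoxide at the tertiary carbon (Lewis-acid epoxy ester lactonisation) to give hydroxy δ-lactone F1. TESCl and imidazole give lactone silyl ether F2. DIBAL-H at −78 °C gives lactol F3. BF3·OEt2 at −40 °C ionises the lactol to the cation of 14 and ring B closes the oxepine (Friedel–Crafts arylation of a lactol, as in C-aryl glycoside synthesis), which rejoins the route at 15.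

2. Step 10. What may go wrong: hydride abstraction at the benzylic and allylic prenyl methylene of ring A, or further oxidation of the electron-rich enol ether once it has formed.

   Fallback, from 5 to 16: the prenyl group is introduced only after the dehydrogenation. LiHMDS converts 5 into lithium enolate F4, which is alkylated with 10 to iodo epoxy ester F5. DIBAL-H gives iodo epoxy aldehyde F6. The conditions of step 9 give, through iodo oxocarbenium triflate F7, the iodo dihydro compound F8. DDQ then gives iodo dibenzoxepine F9, which has no prenyl group to be attacked. Stille coupling with 6 as in step 4 rejoins the route at 16.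

3. Step 7. What may go wrong: slow displacement at the β-branched oxiranylmethyl bromide, so that self-condensation of the enolate, attack at bromine or opening of the epoxide compete.

   Fallback, from 9 to 12: the halide is replaced by a sulfonate that reacts far below the temperature at which these side reactions start. Tf2O and 2,6-lutidine (CH2Cl2, −78 °C) convert 9 into epoxyneryl triflate F10, which is added cold to enolate 11 at −78 °C; this bypasses 10 and rejoins the route at 12.

Further compounds
F1 | step 9 | hydroxy δ-lactone (O1–C2 closed, C3–OH free, lactone carbonyl at Ca) | CC(C)=CCC[C@]1(C)OC(=O)C(C[C@@H]1O)c1cc(CC=C(C)C)c(O[Si](C(C)C)(C(C)C)C(C)C)cc1Oc1cccc(O[Si](C)(C)C(C)(C)C)c1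
F2 | step 9 | C3-triethylsilyl ether of the δ-lactone | CC(C)=CCC[C@]1(C)OC(=O)C(C[C@@H]1O[Si](CC)(CC)CC)c1cc(CC=C(C)C)c(O[Si](C(C)C)(C(C)C)C(C)C)cc1Oc1cccc(O[Si](C)(C)C(C)(C)C)c1
F3 | step 9 | lactol (Ca hemiacetal) | CC(C)=CCC[C@]1(C)OC(O)C(C[C@@H]1O[Si](CC)(CC)CC)c1cc(CC=C(C)C)c(O[Si](C(C)C)(C(C)C)C(C)C)cc1Oc1cccc(O[Si](C)(C)C(C)(C)C)c1
F4 | step 10 | lithium enolate of iodo ester 5 | [Li+].COC([O-])=Cc1cc(I)c(O[Si](C(C)C)(C(C)C)C(C)C)cc1Oc1cccc(O[Si](C)(C)C(C)(C)C)c1
F5 | step 10 | iodo epoxy ester (12 with iodine in place of prenyl) | CC(C)=CCC[C@@]1(C)O[C@H]1CC(C(=O)OC)c1cc(I)c(O[Si](C(C)C)(C(C)C)C(C)C)cc1Oc1cccc(O[Si](C)(C)C(C)(C)C)c1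
F6 | step 10 | iodo epoxy aldehyde (13 with iodine in place of prenyl) | CC(C)=CCC[C@@]1(C)O[C@H]1CC(C=O)c1cc(I)c(O[Si](C(C)C)(C(C)C)C(C)C)cc1Oc1cccc(O[Si](C)(C)C(C)(C)C)c1
F7 | step 10 | iodo pyranyl oxocarbenium triflate | CC(C)=CCC[C@]1(C)[O+]=CC(C[C@@H]1O[Si](CC)(CC)CC)c1cc(I)c(O[Si](C(C)C)(C(C)C)C(C)C)cc1Oc1cccc(O[Si](C)(C)C(C)(C)C)c1.[O-]S(=O)(=O)C(F)(F)F
F8 | step 10 | iodo 10,11-dihydro pyrano-dibenzoxepine (15 with iodine in place of prenyl) | CC(C)=CCC[C@]1(C)OC2C(C[C@@H]1O[Si](CC)(CC)CC)c1cc(I)c(O[Si](C(C)C)(C(C)C)C(C)C)cc1Oc1cc(O[Si](C)(C)C(C)(C)C)ccc12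
F9 | step 10 | iodo pyrano-dibenzo[b,f]oxepine (16 with iodine in place of prenyl) | CC(C)=CCC[C@]1(C)OC2=C(C[C@@H]1O[Si](CC)(CC)CC)c1cc(I)c(O[Si](C(C)C)(C(C)C)C(C)C)cc1Oc1cc(O[Si](C)(C)C(C)(C)C)ccc12
F10 | step 7 | (2S,3R)-2,3-epoxyneryl trifluoromethanesulfonate | CC(C)=CCC[C@@]1(C)O[C@H]1COS(=O)(=O)C(F)(F)F
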